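**Plan**

- Retrosynthesis: the 6,6'-biaryl bond is cut first (Suzuki–Miyaura), giving two chromanones that descend from one monomer. In the monomer the pyranone ring is cut at C2–C3 and C4–C4a, which takes out a two-carbon unit (ethoxyacetylene) and leaves an acyclic α-fluoro-α-aryloxy ester. This is cut at C2–C1' (glycolate aldol) and at the aryl ether O–CH2 bond.
- Forward: aryl ether, then the aldol chain, then the tertiary fluoride, then the pyranone ring closed onto the existing arene, then C6 bromination. One portion is borylated (open, benzyl-protected half), one portion is debenzylated and lactonised (lactone half); biaryl union and a global hydrogenolysis finish the route.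
- Enabling feature: once fluoride leaves C2, the aryl ether oxygen O1 on C2 and the arene bond C8a=C4a form a 2-oxadiene (C2=O1–C8a=C4a). C4a lies between O1 and the C5 oxygen and is the only free ortho position, because C8 carries a temporary chlorine. The chlorine also steers bromination to C6 and is removed in the last step.
- Stereochemistry: C2' comes from an Evans alkylation and C1' from an Evans syn glycolate aldol (auxiliary control). The quaternary C2 comes from 1,2-induction by C1' in the key step (Felkin–Anh). Both halves inherit the same (2S,1'R,2'S) set from the common monomer.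

Key step: step 11

Remark: locants follow chroman-4-one numbering (O1, C2, C3, C4, C4a, C5 to C8, C8a); C1' is the side-chain carbinol carbon and C2' the methyl-bearing carbon. Compound 15 is used as a mixture of C2 epimers because C2 becomes planar in step 11.

**Route**

Step 1
Reactants: 1 3-(benzyloxy)phenol
Product: 2 5-(benzyloxy)-2-chlorophenol
Conditions: SO2Cl2 (1.0 equiv), 2,2,6,6-tetramethylpiperidine (cat.), toluene, 0 °C → rt
Reagents that add atoms: sulfuryl chloride, ClS(Cl)(=O)=O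
Why: Amine-catalysed ortho-selective electrophilic chlorination of a phenol, in which the N-chloroamine is delivered by hydrogen bonding to the OH; of the two ortho sites only C6 is unhindered, and it is also para to the benzyloxy group.

Step 2
Reactants: 2 5-(benzyloxy)-2-chlorophenol; 3 (S)-4-benzyl-3-(chloroacetyl)oxazolidin-2-one
Product: 4 (S)-4-benzyl-3-{[5-(benzyloxy)-2-chlorophenoxy]acetyl}oxazolidin-2-one
Conditions: K2CO3, NaI (cat.), acetone, rt
Reagents that add atoms: none
Why: Williamson ether synthesis, an SN2 displacement of the activated α-chloro imide by the phenoxide with iodide catalysis.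

Step 3
Reactants: 5 (R)-4-benzyl-3-propanoyloxazolidin-2-one; 6 tert-butyl bromoacetate
Product: 7 tert-butyl (S)-4-[(R)-4-benzyl-2-oxooxazolidin-3-yl]-3-methyl-4-oxobutanoate
Conditions: NaHMDS, THF, −78 °C; then 6, −78 → −40 °C
Reagents that add atoms: none
Why: Evans asymmetric alkylation; the chelated Z-sodium enolate is alkylated on the face opposite the auxiliary benzyl group, which sets the methyl-bearing center (later C2') as S.

Step 4
Reactants: 7 tert-butyl (S)-4-[(R)-4-benzyl-2-oxooxazolidin-3-yl]-3-methyl-4-oxobutanoate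
Product: 8 tert-butyl (S)-4-hydroxy-3-methylbutanoate
Conditions: LiBH4, MeOH (1 equiv), THF, 0 °C
Reagents that add atoms: none
Why: Reductive cleavage of the N-acyl oxazolidinone by LiBH4, which should leave the tert-butyl ester and the stereocenter untouched.

Step 5
Reactants: 8 tert-butyl (S)-4-hydroxy-3-methylbutanoate
Product: 9 tert-butyl (S)-3-methyl-4-oxobutanoate
Conditions: Dess–Martin periodinane, CH2Cl2, 0 °C → rt; used at once
Reagents that add atoms: none
Why: Dess–Martin oxidation of the primary alcohol under non-basic conditions, so that the α-stereocenter of the aldehyde should not epimerise.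

Step 6
Reactants: 4 (S)-4-benzyl-3-{[5-(benzyloxy)-2-chlorophenoxy]acetyl}oxazolidin-2-one; 9 tert-butyl (S)-3-methyl-4-oxobutanoate
Product: 10 tert-butyl (3S,4R,5S)-6-[(S)-4-benzyl-2-oxooxazolidin-3-yl]-5-[5-(benzyloxy)-2-chlorophenoxy]-4-hydroxy-3-methyl-6-oxohexanoate
Conditions: Bu2BOTf, Et3N, CH2Cl2, −78 → 0 °C; 9, −78 → 0 °C; then pH 7 buffer, MeOH, H2O2, 0 °C
Reagents that add atoms: none
Why: Evans syn aldol reaction of a glycolate imide; the Z-boron enolate reacts through a Zimmerman–Traxler chair whose enolate face is fixed by the auxiliary, which sets C1' as R by reagent control (C2 is set as well but is made planar in step 11).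

Step 7
Reactants: 10 tert-butyl (3S,4R,5S)-6-[(S)-4-benzyl-2-oxooxazolidin-3-yl]-5-[5-(benzyloxy)-2-chlorophenoxy]-4-hydroxy-3-methyl-6-oxohexanoate
Product: 11 tert-butyl (3S,4R,5S)-6-[(S)-4-benzyl-2-oxooxazolidin-3-yl]-4-(benzyloxy)-5-[5-(benzyloxy)-2-chlorophenoxy]-3-methyl-6-oxohexanoate
Conditions: 2-benzyloxy-1-methylpyridinium triflate, MgO, PhCF3, 85 °C
Reagents that add atoms: 2-benzyloxy-1-methylpyridinium triflate, C[n+]1ccccc1OCc1ccccc1.[O-]S(=O)(=O)C(F)(F)F
Why: Neutral benzyl transfer from the 2-benzyloxypyridinium salt (Dudley benzylation) should protect the hindered aldol hydroxyl without base or acid, so that neither retro-aldol cleavage nor lactonisation onto the tert-butyl ester is triggered.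

Step 8
Reactants: 11 tert-butyl (3S,4R,5S)-6-[(S)-4-benzyl-2-oxooxazolidin-3-yl]-4-(benzyloxy)-5-[5-(benzyloxy)-2-chlorophenoxy]-3-methyl-6-oxohexanoate
Product: 12 6-tert-butyl 1-methyl (2S,3R,4S)-3-(benzyloxy)-2-[5-(benzyloxy)-2-chlorophenoxy]-4-methylhexanedioate
Conditions: MeMgBr, MeOH, CH2Cl2, 0 °C
Reagents that add atoms: methanol, CO
Why: Transesterification of the activated exocyclic imide carbonyl by chelating MeOMgBr should release the auxiliary and give the methyl ester that the target carries at C2.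

Step 9
Reactants: 12 6-tert-butyl 1-methyl (2S,3R,4S)-3-(benzyloxy)-2-[5-(benzyloxy)-2-chlorophenoxy]-4-methylhexanedioate
Product: 13 (3S,4R,5S)-4-(benzyloxy)-5-[5-(benzyloxy)-2-chlorophenoxy]-6-methoxy-3-methyl-6-oxohexanoic acid
Conditions: TFA/CH2Cl2 (1:4), 0 °C → rt
Reagents that add atoms: none
Why: Acidolysis of the tert-butyl ester (loss of isobutene) should free the remote carboxylic acid while the benzyl ethers and the methyl ester stay.

Step 10
Reactants: 13 (3S,4R,5S)-4-(benzyloxy)-5-[5-(benzyloxy)-2-chlorophenoxy]-6-methoxy-3-methyl-6-oxohexanoic acid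
Product: 15 6-benzyl 1-methyl (3R,4S)-3-(benzyloxy)-2-[5-(benzyloxy)-2-chlorophenoxy]-2-fluoro-4-methylhexanedioate (both C2 epimers), via fluoro acid 14 (not isolated)
Conditions: KHMDS (2.2 equiv), THF, −78 °C; NFSI, −78 → −40 °C; then BnBr, DMF, −40 °C → rt
Reagents that add atoms: N-fluorobenzenesulfonimide, O=S(=O)(c1ccccc1)N(F)S(=O)(=O)c1ccccc1; benzyl bromide, BrCc1ccccc1
Why: Electrophilic fluorination of an ester enolate with NFSI followed by carboxylate alkylation; with the remote acid held as its carboxylate, the second equivalent of base can only remove the α-aryloxy C2–H, so the enolate should form at C2 alone.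

Step 11
Reactants: 15 6-benzyl 1-methyl (3R,4S)-3-(benzyloxy)-2-[5-(benzyloxy)-2-chlorophenoxy]-2-fluoro-4-methylhexanedioate; 16 ethoxyacetylene
Product: 18 methyl (2S)-5-(benzyloxy)-2-[(1R,2S)-1,4-bis(benzyloxy)-2-methyl-4-oxobutyl]-8-chloro-4-oxochromane-2-carboxylate, via enol ether 17 (not isolated)
Conditions: 16 (3 equiv), BF3·OEt2 (2.5 equiv), CH2Cl2, −78 → −30 °C; then 1 M HCl, THF, 0 °C → rt
Reagents that add atoms: water, O
Why: Proposed new method: BF3 abstracts fluoride from C2 of 15 to give the O-aryl oxocarbenium ion (the 2-oxadiene C2=O1–C8a=C4a), the terminal carbon of ethoxyacetylene adds to C2 (bond C2–C3) to give a ketene-oxonium (α-ethoxy vinyl) cation at C4, and C4a attacks this cation (bond C4–C4a) with loss of a proton, so that enol ether 17 forms and is hydrolysed to the ketone on acidic work-up. The closest known reaction type is the oxa-Povarov reaction, the stepwise formal [4+2] cycloaddition of aryl oxocarbenium ions with alkenes to chromans, together with the Lewis acid addition of ynol ethers and ynamides to oxocarbenium ions; new here are the alkyne partner at the ketone oxidation level and the tertiary, ester-bearing cation. The pyranone ring closes by electrophilic aromatic substitution, a 6-exo-dig attack of C4a on C4 with respect to the C4=O bond of the ketene-oxonium ion, the C3=C4 bond ending up inside the ring. The new quaternary stereocenter C2 is controlled by the adjacent C1' benzyloxy stereocenter: in the Felkin–Anh arrangement the C1'–O bond is anti to the incoming alkyne, which passes the C1' hydrogen and from (1'R) should give (2S), and a chelate between the C1' oxygen and the ester carbonyl predicts the same face. Regioselectivity between the two positions ortho to O1 is needed and is secured by the chlorine at C8, which leaves C4a (activated by O1 and by the C5 benzyloxy group) as the only site within reach. Proton loss from C1' of the cation is the competing path, and low temperature with an excess of the ynol ether present from the start is meant to suppress it.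

Step 12
Reactants: 18 methyl (2S)-5-(benzyloxy)-2-[(1R,2S)-1,4-bis(benzyloxy)-2-methyl-4-oxobutyl]-8-chloro-4-oxochromane-2-carboxylate
Product: 19 methyl (2S)-5-(benzyloxy)-2-[(1R,2S)-1,4-bis(benzyloxy)-2-methyl-4-oxobutyl]-6-bromo-8-chloro-4-oxochromane-2-carboxylate
Conditions: NBS, MeCN, 0 °C → rt, dark
Reagents that add atoms: N-bromosuccinimide, O=C1CCC(=O)N1Br
Why: Electrophilic aromatic bromination; C6 is para to O1 and ortho to the C5 benzyloxy group and is the only activated free position because C8 is chlorinated.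

Step 13
Reactants: 19 methyl (2S)-5-(benzyloxy)-2-[(1R,2S)-1,4-bis(benzyloxy)-2-methyl-4-oxobutyl]-6-bromo-8-chloro-4-oxochromane-2-carboxylate
Product: 20 methyl (2S)-5-(benzyloxy)-2-[(1R,2S)-1,4-bis(benzyloxy)-2-methyl-4-oxobutyl]-8-chloro-4-oxo-6-(4,4,5,5-tetramethyl-1,3,2-dioxaborolan-2-yl)chromane-2-carboxylate
Conditions: B2pin2, PdCl2(dppf), KOAc, 1,4-dioxane, 80 °C
Reagents that add atoms: bis(pinacolato)diboron, CC1(C)OB(OC1(C)C)B1OC(C)(C)C(C)(C)O1
Why: Miyaura borylation of the aryl bromide by zerovalent palladium formed in situ; the C8 chloride should not undergo oxidative addition with this catalyst.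

Step 14
Reactants: 19 methyl (2S)-5-(benzyloxy)-2-[(1R,2S)-1,4-bis(benzyloxy)-2-methyl-4-oxobutyl]-6-bromo-8-chloro-4-oxochromane-2-carboxylate
Product: 22 methyl (2S)-6-bromo-8-chloro-5-hydroxy-2-[(2R,3S)-3-methyl-5-oxotetrahydrofuran-2-yl]-4-oxochromane-2-carboxylate, via hydroxy acid 21 (not isolated)
Conditions: BCl3 (6 equiv), C6HMe5 (6 equiv), CH2Cl2, −78 → 0 °C; then TsOH·H2O (cat.), toluene, 50 °C
Reagents that add atoms: none
Why: BCl3 cleaves the aryl benzyl ether (helped by chelation to the C4 carbonyl), the alkyl benzyl ether and the benzyl ester with pentamethylbenzene as non-basic benzyl cation scavenger, and the freed γ-hydroxy acid should close to the γ-lactone under acid catalysis (5-exo-trig) without touching a stereocenter.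

Step 15
Reactants: 20 methyl (2S)-5-(benzyloxy)-2-[(1R,2S)-1,4-bis(benzyloxy)-2-methyl-4-oxobutyl]-8-chloro-4-oxo-6-(4,4,5,5-tetramethyl-1,3,2-dioxaborolan-2-yl)chromane-2-carboxylate; 22 methyl (2S)-6-bromo-8-chloro-5-hydroxy-2-[(2R,3S)-3-methyl-5-oxotetrahydrofuran-2-yl]-4-oxochromane-2-carboxylate
Product: 23 methyl (2S)-5-(benzyloxy)-2-[(1R,2S)-1,4-bis(benzyloxy)-2-methyl-4-oxobutyl]-8-chloro-6-{(2S)-8-chloro-5-hydroxy-2-(methoxycarbonyl)-2-[(2R,3S)-3-methyl-5-oxotetrahydrofuran-2-yl]-4-oxochroman-6-yl}-4-oxochromane-2-carboxylate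
Conditions: PdCl2(dppf), K3PO4, 1,4-dioxane/H2O (10:1), 60 °C
Reagents that add atoms: none
Why: Suzuki–Miyaura cross-coupling of aryl bromide and aryl boronate; only two ortho substituents flank the new bond, so no stable biaryl axis arises, and the aryl chlorides should stay intact with this catalyst.

Step 16
Reactants: 23 methyl (2S)-5-(benzyloxy)-2-[(1R,2S)-1,4-bis(benzyloxy)-2-methyl-4-oxobutyl]-8-chloro-6-{(2S)-8-chloro-5-hydroxy-2-(methoxycarbonyl)-2-[(2R,3S)-3-methyl-5-oxotetrahydrofuran-2-yl]-4-oxochroman-6-yl}-4-oxochromane-2-carboxylate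
Product: 24 (3S,4R)-4-hydroxy-4-[(2S)-5-hydroxy-6-{(2S)-5-hydroxy-2-(methoxycarbonyl)-2-[(2R,3S)-3-methyl-5-oxotetrahydrofuran-2-yl]-4-oxochroman-6-yl}-2-(methoxycarbonyl)-4-oxochroman-2-yl]-3-methylbutanoic acid (CNP0517857.1)
Conditions: H2 (1 atm), Pd/C, NaOAc, EtOAc/MeOH, rt; work-up at pH 4
Reagents that add atoms: none
Why: Heterogeneous hydrogenolysis should remove the two benzyl ethers and the benzyl ester and reduce both aryl C–Cl bonds (acetate takes up the HCl), which frees the γ-hydroxy acid under near-neutral conditions in which it should not lactonise.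

**Compound list**

1 | 3-(benzyloxy)phenol | Oc1cccc(OCc2ccccc2)c1 | starting material
2 | 5-(benzyloxy)-2-chlorophenol | Oc1cc(OCc2ccccc2)ccc1Cl | intermediate
3 | (S)-4-benzyl-3-(chloroacetyl)oxazolidin-2-one | O=C(CCl)N1[C@@H](Cc2ccccc2)COC1=O | starting material
4 | (S)-4-benzyl-3-{[5-(benzyloxy)-2-chlorophenoxy]acetyl}oxazolidin-2-one | O=C(COc1cc(OCc2ccccc2)ccc1Cl)N1[C@@H](Cc2ccccc2)COC1=O | intermediate
5 | (R)-4-benzyl-3-propanoyloxazolidin-2-one | CCC(=O)N1[C@H](Cc2ccccc2)COC1=O | starting material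
6 | tert-butyl bromoacetate | BrCC(=O)OC(C)(C)C | starting material
7 | tert-butyl (S)-4-[(R)-4-benzyl-2-oxooxazolidin-3-yl]-3-methyl-4-oxobutanoate | C[C@@H](CC(=O)OC(C)(C)C)C(=O)N1[C@H](Cc2ccccc2)COC1=O | intermediate
8 | tert-butyl (S)-4-hydroxy-3-methylbutanoate | OC[C@@H](C)CC(=O)OC(C)(C)C | intermediate
9 | tert-butyl (S)-3-methyl-4-oxobutanoate | O=C[C@@H](C)CC(=O)OC(C)(C)C | intermediate
10 | tert-butyl (3S,4R,5S)-6-[(S)-4-benzyl-2-oxooxazolidin-3-yl]-5-[5-(benzyloxy)-2-chlorophenoxy]-4-hydroxy-3-methyl-6-oxohexanoate | O=C(N1[C@@H](Cc2ccccc2)COC1=O)[C@@H](Oc1cc(OCc2ccccc2)ccc1Cl)[C@H](O)[C@@H](C)CC(=O)OC(C)(C)C | intermediate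
11 | tert-butyl (3S,4R,5S)-6-[(S)-4-benzyl-2-oxooxazolidin-3-yl]-4-(benzyloxy)-5-[5-(benzyloxy)-2-chlorophenoxy]-3-methyl-6-oxohexanoate | O=C(N1[C@@H](Cc2ccccc2)COC1=O)[C@@H](Oc1cc(OCc2ccccc2)ccc1Cl)[C@H](OCc1ccccc1)[C@@H](C)CC(=O)OC(C)(C)C | intermediate
12 | 6-tert-butyl 1-methyl (2S,3R,4S)-3-(benzyloxy)-2-[5-(benzyloxy)-2-chlorophenoxy]-4-methylhexanedioate | COC(=O)[C@@H](Oc1cc(OCc2ccccc2)ccc1Cl)[C@H](OCc1ccccc1)[C@@H](C)CC(=O)OC(C)(C)C | intermediate
13 | (3S,4R,5S)-4-(benzyloxy)-5-[5-(benzyloxy)-2-chlorophenoxy]-6-methoxy-3-methyl-6-oxohexanoic acid | COC(=O)[C@@H](Oc1cc(OCc2ccccc2)ccc1Cl)[C@H](OCc1ccccc1)[C@@H](C)CC(=O)O | intermediate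
14 | (3S,4R)-4-(benzyloxy)-5-[5-(benzyloxy)-2-chlorophenoxy]-5-fluoro-6-methoxy-3-methyl-6-oxohexanoic acid (C5 epimers) | COC(=O)C(F)(Oc1cc(OCc2ccccc2)ccc1Cl)[C@H](OCc1ccccc1)[C@@H](C)CC(=O)O | intermediate
15 | 6-benzyl 1-methyl (3R,4S)-3-(benzyloxy)-2-[5-(benzyloxy)-2-chlorophenoxy]-2-fluoro-4-methylhexanedioate (C2 epimers) | COC(=O)C(F)(Oc1cc(OCc2ccccc2)ccc1Cl)[C@H](OCc1ccccc1)[C@@H](C)CC(=O)OCc1ccccc1 | intermediate
16 | ethoxyacetylene | C#COCC | starting material
17 | methyl (2S)-5-(benzyloxy)-2-[(1R,2S)-1,4-bis(benzyloxy)-2-methyl-4-oxobutyl]-8-chloro-4-ethoxy-2H-chromene-2-carboxylate | COC(=O)[C@@]1([C@H](OCc2ccccc2)[C@@H](C)CC(=O)OCc2ccccc2)C=C(OCC)c2c(OCc3ccccc3)ccc(Cl)c2O1 | intermediate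
18 | methyl (2S)-5-(benzyloxy)-2-[(1R,2S)-1,4-bis(benzyloxy)-2-methyl-4-oxobutyl]-8-chloro-4-oxochromane-2-carboxylate | COC(=O)[C@@]1([C@H](OCc2ccccc2)[C@@H](C)CC(=O)OCc2ccccc2)CC(=O)c2c(OCc3ccccc3)ccc(Cl)c2O1 | intermediate
19 | methyl (2S)-5-(benzyloxy)-2-[(1R,2S)-1,4-bis(benzyloxy)-2-methyl-4-oxobutyl]-6-bromo-8-chloro-4-oxochromane-2-carboxylate | COC(=O)[C@@]1([C@H](OCc2ccccc2)[C@@H](C)CC(=O)OCc2ccccc2)CC(=O)c2c(OCc3ccccc3)c(Br)cc(Cl)c2O1 | intermediate
20 | methyl (2S)-5-(benzyloxy)-2-[(1R,2S)-1,4-bis(benzyloxy)-2-methyl-4-oxobutyl]-8-chloro-4-oxo-6-(4,4,5,5-tetramethyl-1,3,2-dioxaborolan-2-yl)chromane-2-carboxylate | COC(=O)[C@@]1([C@H](OCc2ccccc2)[C@@H](C)CC(=O)OCc2ccccc2)CC(=O)c2c(OCc3ccccc3)c(B3OC(C)(C)C(C)(C)O3)cc(Cl)c2O1 | intermediate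
21 | (3S,4R)-4-[(2S)-6-bromo-8-chloro-5-hydroxy-2-(methoxycarbonyl)-4-oxochroman-2-yl]-4-hydroxy-3-methylbutanoic acid | COC(=O)[C@@]1([C@H](O)[C@@H](C)CC(=O)O)CC(=O)c2c(O)c(Br)cc(Cl)c2O1 | intermediate
22 | methyl (2S)-6-bromo-8-chloro-5-hydroxy-2-[(2R,3S)-3-methyl-5-oxotetrahydrofuran-2-yl]-4-oxochromane-2-carboxylate | COC(=O)[C@@]1([C@@H]2OC(=O)C[C@@H]2C)CC(=O)c2c(O)c(Br)cc(Cl)c2O1 | intermediate
23 | methyl (2S)-5-(benzyloxy)-2-[(1R,2S)-1,4-bis(benzyloxy)-2-methyl-4-oxobutyl]-8-chloro-6-{(2S)-8-chloro-5-hydroxy-2-(methoxycarbonyl)-2-[(2R,3S)-3-methyl-5-oxotetrahydrofuran-2-yl]-4-oxochroman-6-yl}-4-oxochromane-2-carboxylate | COC(=O)[C@@]1([C@H](OCc2ccccc2)[C@@H](C)CC(=O)OCc2ccccc2)CC(=O)c2c(OCc3ccccc3)c(-c3cc(Cl)c4c(c3O)C(=O)C[C@@](C(=O)OC)([C@@H]3OC(=O)C[C@@H]3C)O4)cc(Cl)c2O1 | intermediate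
24 | (3S,4R)-4-hydroxy-4-[(2S)-5-hydroxy-6-{(2S)-5-hydroxy-2-(methoxycarbonyl)-2-[(2R,3S)-3-methyl-5-oxotetrahydrofuran-2-yl]-4-oxochroman-6-yl}-2-(methoxycarbonyl)-4-oxochroman-2-yl]-3-methylbutanoic acid | COC(=O)[C@@]1([C@H](O)[C@@H](C)CC(=O)O)CC(=O)c2c(ccc(-c3ccc4c(c3O)C(=O)C[C@@](C(=O)OC)([C@@H]3OC(=O)C[C@@H]3C)O4)c2O)O1 | target

**Step count**

Total steps: 16. Longest linear sequence: 13 (steps 3 to 13, 15 and 16).

**Steps most likely to fail**

Step 11 (proposed new method). Proton loss from C1' of the ester-destabilised oxocarbenium ion may outrun C–C bond formation, the Lewis acid may oligomerise the ynol ether, and the vinyl cation may be captured by an oxygen atom instead of the arene. The fallback forms the two bonds one after the other with known chemistry. It sets out from 15: a Mukaiyama-type substitution of the tertiary fluoride with the tert-butyldimethylsilyl ketene acetal of tert-butyl acetate (BF3·OEt2, CH2Cl2, −78 °C; same Felkin–Anh control, and a far stronger nucleophile) should give 7-benzyl 1-tert-butyl (3S,4R,5S)-4-(benzyloxy)-3-[5-(benzyloxy)-2-chlorophenoxy]-3-(methoxycarbonyl)-5-methylheptanedioate F1. TFA then removes the tert-butyl group to give (3S,4R,5S)-7-(benzyloxy)-4-(benzyloxy)-3-[5-(benzyloxy)-2-chlorophenoxy]-3-(methoxycarbonyl)-5-methyl-7-oxoheptanoic acid F2. Intramolecular Friedel–Crafts acylation of this 3-aryloxypropanoic acid (trifluoroacetic anhydride, CH2Cl2, 0 °C → rt) can only close at C4a and comes back to the route at 18.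

Step 10. β-Elimination of the C1' benzyloxy group from the C2 enolate and incomplete enolisation of the hindered C2–H may compete with fluorination. The fallback fluorinates before the chain is built, so that no β-leaving group and no second ester are present. It sets out from 2 and 9: alkylation of 2 with methyl bromoacetate (K2CO3, acetone) gives methyl [5-(benzyloxy)-2-chlorophenoxy]acetate F3. Enolisation (LDA, THF, −78 °C) and NFSI give methyl 2-[5-(benzyloxy)-2-chlorophenoxy]-2-fluoroacetate F4. Its lithium enolate adds to aldehyde 9 under Felkin–Anh control (substrate control at C1', minor C1' epimer removed by chromatography) to give 6-tert-butyl 1-methyl (3R,4S)-2-[5-(benzyloxy)-2-chlorophenoxy]-2-fluoro-3-hydroxy-4-methylhexanedioate F5. Benzylation as in step 7 gives 6-tert-butyl 1-methyl (3R,4S)-3-(benzyloxy)-2-[5-(benzyloxy)-2-chlorophenoxy]-2-fluoro-4-methylhexanedioate F6. TFA then gives the fluoro acid 14, where the fallback comes back to the route; BnBr with KHCO3 in DMF converts 14 into 15.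

Step 15. Base may open the chromanone by a retro-oxa-Michael reaction with loss of the C2 configuration, and the boronate may undergo protodeboronation before transmetalation. The fallback joins the rings without base. It sets out from 19: stannylation with hexamethylditin (Pd(PPh3)4, toluene, 100 °C) gives methyl (2S)-5-(benzyloxy)-2-[(1R,2S)-1,4-bis(benzyloxy)-2-methyl-4-oxobutyl]-8-chloro-4-oxo-6-(trimethylstannyl)chromane-2-carboxylate F7. Stille coupling of F7 with bromide 22 (Pd(PPh3)4, CuI, DMF, 50 °C) comes back to the route at 23.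

**Further compounds**

F1 | step 11 | 7-benzyl 1-tert-butyl (3S,4R,5S)-4-(benzyloxy)-3-[5-(benzyloxy)-2-chlorophenoxy]-3-(methoxycarbonyl)-5-methylheptanedioate | COC(=O)[C@@](CC(=O)OC(C)(C)C)(Oc1cc(OCc2ccccc2)ccc1Cl)[C@H](OCc1ccccc1)[C@@H](C)CC(=O)OCc1ccccc1
F2 | step 11 | (3S,4R,5S)-7-(benzyloxy)-4-(benzyloxy)-3-[5-(benzyloxy)-2-chlorophenoxy]-3-(methoxycarbonyl)-5-methyl-7-oxoheptanoic acid | COC(=O)[C@@](CC(=O)O)(Oc1cc(OCc2ccccc2)ccc1Cl)[C@H](OCc1ccccc1)[C@@H](C)CC(=O)OCc1ccccc1
F3 | step 10 | methyl [5-(benzyloxy)-2-chlorophenoxy]acetate | COC(=O)COc1cc(OCc2ccccc2)ccc1Cl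
F4 | step 10 | methyl 2-[5-(benzyloxy)-2-chlorophenoxy]-2-fluoroacetate | COC(=O)C(F)Oc1cc(OCc2ccccc2)ccc1Cl
F5 | step 10 | 6-tert-butyl 1-methyl (3R,4S)-2-[5-(benzyloxy)-2-chlorophenoxy]-2-fluoro-3-hydroxy-4-methylhexanedioate | COC(=O)C(F)(Oc1cc(OCc2ccccc2)ccc1Cl)[C@H](O)[C@@H](C)CC(=O)OC(C)(C)C
F6 | step 10 | 6-tert-butyl 1-methyl (3R,4S)-3-(benzyloxy)-2-[5-(benzyloxy)-2-chlorophenoxy]-2-fluoro-4-methylhexanedioate | COC(=O)C(F)(Oc1cc(OCc2ccccc2)ccc1Cl)[C@H](OCc1ccccc1)[C@@H](C)CC(=O)OC(C)(C)C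
F7 | step 15 | methyl (2S)-5-(benzyloxy)-2-[(1R,2S)-1,4-bis(benzyloxy)-2-methyl-4-oxobutyl]-8-chloro-4-oxo-6-(trimethylstannyl)chromane-2-carboxylate | COC(=O)[C@@]1([C@H](OCc2ccccc2)[C@@H](C)CC(=O)OCc2ccccc2)CC(=O)c2c(OCc3ccccc3)c([Sn](C)(C)C)cc(Cl)c2O1
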